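**Retrosynthetic overview**
1. The target is a 3,5-disubstituted furan-2(5H)-one; its only ring is opened at the ring O1–C5 bond, which leads back (after loss of a tert-butyl group) to an axially chiral tert-butyl 2,3-allenoate.
2. Enabling feature: in the ring O1–C2(=O)–C3=C4–C5, C4 carries only hydrogen, the carboxyl carbon C2 sits on C3, and C5 is the single stereocentre. The C3=C4–C5 segment is therefore the cycloisomer of an allene C3=C4=C5 whose ester oxygen lies 1,5 to C5 and whose axis stores the C5 configuration.
3. The allenoate is cut at C3–C4 into a terminal alkyne (C4, C5 and the C5 side chain) and an α-diazo ester (O1, C2, C3 and the C3 side chain). The forward step is a formal (3+2) annulation of two achiral halves that makes C3–C4, the axis, O1–C5, the ring and the stereocentre in one telescoped operation.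
4. The alkyne comes from prenyl acetate (allylic oxidation, bromide, copper alkynylation). The diazo ester comes from 5-bromo-2-methylpent-2-ene (allylic oxidation, acetylation, acetoacetate alkylation, deacylative diazo transfer). Both (E)-allylic acetates are carried from the start.
5. Ring order: the butenolide is the only ring and is formed in the last step.

Key step: step 9

Assumption: the sense of axial induction of the copper/bis(oxazoline) catalyst for this alkyne–diazoester pair cannot be predicted with certainty; the route is written for the ligand antipode that gives the (Sa)-allenoate (the ligand being Ph-BOX, 2,2'-(propane-2,2-diyl)bis[4-phenyl-4,5-dihydrooxazole]), and a first run would show which one that is.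

**Step 1**
Reactants: 1 prenyl acetate (3-methylbut-2-en-1-yl acetate)
Product: 2 (E)-4-hydroxy-3-methylbut-2-en-1-yl acetate
Conditions: SeO2 (30 mol %), t-BuOOH (2 equiv), salicylic acid (10 mol %), CH2Cl2, rt
Reagents that add atoms: tert-butyl hydroperoxide, CC(C)(C)OO (oxygen relayed through catalytic SeO2, O=[Se]=O)
Why: SeO2-catalysed allylic oxidation (ene reaction, then [2,3]-sigmatropic shift) attacks only the (E)-methyl group of a trisubstituted alkene, so the E allylic alcohol should form and the acetate is inert.

**Step 2**
Reactants: 2 (E)-4-hydroxy-3-methylbut-2-en-1-yl acetate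
Product: 3 (E)-4-bromo-3-methylbut-2-en-1-yl acetate
Conditions: CBr4, PPh3, CH2Cl2, 0 °C
Reagents that add atoms: carbon tetrabromide, BrC(Br)(Br)Br
Why: The Appel reaction converts a primary allylic alcohol into the bromide under neutral conditions, without allylic transposition, E/Z isomerisation or loss of the acetate.

**Step 3**
Reactants: 3 (E)-4-bromo-3-methylbut-2-en-1-yl acetate; 4 ethynyltrimethylsilane
Product: 5 (E)-3-methyl-6-(trimethylsilyl)hex-2-en-5-yn-1-yl acetate
Conditions: CuI (10 mol %), NaI (20 mol %), K2CO3, DMF, rt
Reagents that add atoms: none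
Why: Copper-catalysed alkynylation of an allylic halide; the copper acetylide formed under carbonate conditions should displace the primary bromide at the unhindered carbon (SN2, not SN2′) to give the skipped enyne, and the weak base leaves the acetate intact.

**Step 4**
Reactants: 5 (E)-3-methyl-6-(trimethylsilyl)hex-2-en-5-yn-1-yl acetate
Product: 6 (E)-3-methylhex-2-en-5-yn-1-yl acetate
Conditions: AgNO3 (10 mol %), acetone/H2O, rt
Reagents that add atoms: none
Why: Silver-catalysed protodesilylation of an alkynylsilane runs through a silver acetylide under neutral conditions, so neither acetate cleavage nor base-induced enyne-to-allene isomerisation is expected.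

**Step 5**
Reactants: 7 5-bromo-2-methylpent-2-ene
Product: 8 (E)-5-bromo-2-methylpent-2-en-1-ol
Conditions: SeO2 (30 mol %), t-BuOOH (2 equiv), salicylic acid (10 mol %), CH2Cl2, rt
Reagents that add atoms: tert-butyl hydroperoxide, CC(C)(C)OO (oxygen relayed through catalytic SeO2, O=[Se]=O)
Why: The same SeO2-catalysed allylic oxidation selects the (E)-methyl group of the gem-dimethyl alkene and should give the E alcohol; the primary bromide is inert.

**Step 6**
Reactants: 8 (E)-5-bromo-2-methylpent-2-en-1-ol
Product: 9 (E)-5-bromo-2-methylpent-2-en-1-yl acetate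
Conditions: Ac2O, pyridine, DMAP (5 mol %), CH2Cl2, 0 °C
Reagents that add atoms: acetic anhydride, CC(=O)OC(C)=O
Why: Standard DMAP-catalysed O-acetylation of a primary allylic alcohol; no stereochemical change.

**Step 7**
Reactants: 9 (E)-5-bromo-2-methylpent-2-en-1-yl acetate; 10 tert-butyl acetoacetate
Product: 11 tert-butyl (E)-7-acetoxy-2-acetyl-6-methylhept-5-enoate (racemic)
Conditions: 10 (1.5 equiv), NaH (1.4 equiv), THF, 0 °C; then 9, NaI (10 mol %), DMF, 50 °C
Reagents that add atoms: none
Why: Acetoacetic ester C-alkylation (SN2) of the soft sodium enolate with a primary bromide under iodide catalysis; excess enolate suppresses dialkylation, and the new α-centre is racemic but is erased in step 8.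

**Step 8**
Reactants: 11 tert-butyl (E)-7-acetoxy-2-acetyl-6-methylhept-5-enoate
Product: 12 tert-butyl (E)-7-acetoxy-2-diazo-6-methylhept-5-enoate
Conditions: p-ABSA (1.3 equiv), DBU (1.5 equiv), MeCN, 0 °C to rt
Reagents that add atoms: 4-acetamidobenzenesulfonyl azide, CC(=O)Nc1ccc(cc1)S(=O)(=O)N=[N+]=[N-]
Why: Regitz deacylative diazo transfer: the enolate adds to the sulfonyl azide and the acetyl group is passed to the sulfonamide nitrogen, leaving the α-alkyl α-diazo ester; both esters tolerate DBU at rt.

**Step 9**
Reactants: 6 (E)-3-methylhex-2-en-5-yn-1-yl acetate; 12 tert-butyl (E)-7-acetoxy-2-diazo-6-methylhept-5-enoate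
Product: 14 (5S)-3-[(E)-5-acetoxy-4-methylpent-3-enyl]-5-[(E)-4-acetoxy-2-methylbut-2-enyl]furan-2(5H)-one (target), via tert-butyl (Sa)-allenoate 13 (not isolated)
Conditions: Cu(MeCN)4PF6 (10 mol %), Ph-BOX (12 mol %, enantiomer leading to the S butenolide), i-Pr2NEt (20 mol %), CH2Cl2, 0 °C, slow addition of 12 (1.2 equiv); filtration through a silica plug, then AuCl3 (5 mol %), CH2Cl2, 0 °C to rt
Reagents that add atoms: none
Why: Mechanism: the copper acetylide of 6 intercepts the copper carbene formed from 12 with loss of N2, 1,2-alkynyl migration gives a copper-bound propargyl/allenyl ester enolate and ligand-controlled protonation at the distal alkyne carbon releases the (Sa)-allenoate 13; AuCl3 then coordinates the C4=C5 bond of the allene anti to the ester, the carbonyl oxygen adds to C5, the alkoxy-oxocarbenium ion loses its tert-butyl group as isobutene and the vinylgold at C4 is protonated with retention. The closest known reaction types are the asymmetric copper-catalysed coupling of terminal alkynes with α-alkyl α-diazoesters to 2,4-disubstituted allenoates and the gold-catalysed cycloisomerisation of tert-butyl 2,3-allenoates to butenolides, joined here into a formal (3+2) annulation in which the diazoester supplies O1–C2–C3 and the alkyne C4–C5. The single ring, the furan-2(5H)-one, closes by 5-endo-trig attack of the ester oxygen on the allene terminus C5, which is feasible because the C4=C5 π bond lies in the plane of the ester and points one lobe at that oxygen. The C5 stereocentre is set by axis-to-centre chirality transfer: oxygen can only enter on the ester side of the C4=C5 π bond while gold holds the opposite face, so the (Sa) axis, itself fixed by the chiral copper catalyst, should translate into the S centre. The step needs carbene capture by the acetylide to outrun cyclopropanation of the trisubstituted alkenes and 1,2-hydride shift, which is secured by slow addition of 12 to pre-formed acetylide and by the 4-pentenyl tether of 12, whose internal cyclopropanation would give a strained bicyclo[2.1.0]pentane. It also needs the axis to survive until ring closure, which is secured by the acceptor- and dialkyl-substituted allene that does not ionise on gold and by removal of the amine before the gold stage.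

**Compound list**
1 | prenyl acetate (3-methylbut-2-en-1-yl acetate) | CC(C)=CCOC(C)=O | starting material
2 | (E)-4-hydroxy-3-methylbut-2-en-1-yl acetate | CC(=O)OC/C=C(\C)CO | intermediate
3 | (E)-4-bromo-3-methylbut-2-en-1-yl acetate | CC(=O)OC/C=C(\C)CBr | intermediate
4 | ethynyltrimethylsilane | C#C[Si](C)(C)C | starting material
5 | (E)-3-methyl-6-(trimethylsilyl)hex-2-en-5-yn-1-yl acetate | CC(=O)OC/C=C(\C)CC#C[Si](C)(C)C | intermediate
6 | (E)-3-methylhex-2-en-5-yn-1-yl acetate | CC(=O)OC/C=C(\C)CC#C | intermediate
7 | 5-bromo-2-methylpent-2-ene | CC(C)=CCCBr | starting material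
8 | (E)-5-bromo-2-methylpent-2-en-1-ol | OC/C(C)=C/CCBr | intermediate
9 | (E)-5-bromo-2-methylpent-2-en-1-yl acetate | CC(=O)OC/C(C)=C/CCBr | intermediate
10 | tert-butyl acetoacetate | CC(=O)CC(=O)OC(C)(C)C | starting material
11 | tert-butyl (E)-7-acetoxy-2-acetyl-6-methylhept-5-enoate (racemic) | CC(=O)C(CC/C=C(\C)COC(C)=O)C(=O)OC(C)(C)C | intermediate
12 | tert-butyl (E)-7-acetoxy-2-diazo-6-methylhept-5-enoate | CC(=O)OC/C(C)=C/CCC(=[N+]=[N-])C(=O)OC(C)(C)C | intermediate
13 | tert-butyl (Sa,6E)-8-acetoxy-2-[(E)-5-acetoxy-4-methylpent-3-en-1-yl]-6-methylocta-2,3,6-trienoate | CC(C)(C)OC(=O)C(CC/C=C(\C)COC(C)=O)=[C@@]=C([H])C/C(C)=C/COC(C)=O | intermediate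
14 | (5S)-3-[(E)-5-acetoxy-4-methylpent-3-enyl]-5-[(E)-4-acetoxy-2-methylbut-2-enyl]furan-2(5H)-one | CC(=O)OC/C=C(\C)C[C@H]1C=C(CC/C=C(\C)COC(C)=O)C(=O)O1 | target

**Step count**
Total steps: 9. Longest linear sequence: 5 steps (steps 1–4 then 9, or steps 5–8 then 9).

**Steps most likely to fail**

Step 9. The protonation that sets the allene axis may show insufficient enantiofacial control. The amine may racemise the axis or isomerise the allenoate to a conjugated triene. Chirality transfer may erode during the gold stage. The fallback gives up asymmetric catalysis for resolution and uses a carboxylic acid with silver for the ring closure. It sets out from 6 and 12. Achiral coupling (CuI 10 mol %, Et3N, MeCN, rt) should give the racemic tert-butyl allenoate F1. Ester cleavage (TFA, CH2Cl2, 0 °C) should give the racemic allenoic acid F2. Silver-catalysed lactonisation of the 2,3-allenoic acid (AgNO3 10 mol %, acetone, rt) should give the racemic butenolide F3. Preparative HPLC on an amylose tris(3,5-dimethylphenylcarbamate) stationary phase then separates the enantiomers, and the route is rejoined at 14.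

Step 3. The acetylide may attack in the SN2′ sense, the silyl group may be lost under the carbonate conditions and lead to double allylation, or the skipped enyne may isomerise to a vinylallene. The fallback builds the trisubstituted alkene by carbometalation instead of carrying it from prenyl acetate. It sets out from 4. Deprotonation with EtMgBr and CuCl-catalysed coupling with propargyl bromide (THF, rt) should give trimethyl(penta-1,4-diyn-1-yl)silane F4. Zirconium-catalysed syn-methylalumination of the terminal alkyne (AlMe3, Cp2ZrCl2, CH2Cl2), then n-BuLi and paraformaldehyde, should give (E)-3-methyl-6-(trimethylsilyl)hex-2-en-5-yn-1-ol F5. Acetylation (Ac2O, pyridine) rejoins the route at 5.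

Step 7. E2 loss of HBr from the homoallylic bromide, dialkylation, or acyl transfer from the allylic acetate to the enolate may erode the alkylation. The fallback moves the oxygenation after the C–C bond formation, so the cheap acetate-free bromide can be used in excess. It sets out from 7 and 10. Alkylation (NaH, NaI, THF/DMF, 50 °C) should give tert-butyl 2-acetyl-6-methylhept-5-enoate F6. SeO2-catalysed allylic oxidation (SeO2 30 mol %, t-BuOOH, CH2Cl2, rt) should give tert-butyl (E)-2-acetyl-7-hydroxy-6-methylhept-5-enoate F7. Acetylation (Ac2O, pyridine) rejoins the route at 11.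

**Further compounds**
F1 | step 9 | racemic tert-butyl (6E)-8-acetoxy-2-[(E)-5-acetoxy-4-methylpent-3-en-1-yl]-6-methylocta-2,3,6-trienoate | CC(C)(C)OC(=O)C(CC/C=C(\C)COC(C)=O)=C=CC/C(C)=C/COC(C)=O
F2 | step 9 | racemic (6E)-8-acetoxy-2-[(E)-5-acetoxy-4-methylpent-3-en-1-yl]-6-methylocta-2,3,6-trienoic acid | OC(=O)C(CC/C=C(\C)COC(C)=O)=C=CC/C(C)=C/COC(C)=O
F3 | step 9 | racemic 3-[(E)-5-acetoxy-4-methylpent-3-enyl]-5-[(E)-4-acetoxy-2-methylbut-2-enyl]furan-2(5H)-one | CC(=O)OC/C=C(\C)CC1C=C(CC/C=C(\C)COC(C)=O)C(=O)O1
F4 | step 3 | trimethyl(penta-1,4-diyn-1-yl)silane | C#CCC#C[Si](C)(C)C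
F5 | step 3 | (E)-3-methyl-6-(trimethylsilyl)hex-2-en-5-yn-1-ol | OC/C=C(\C)CC#C[Si](C)(C)C
F6 | step 7 | tert-butyl 2-acetyl-6-methylhept-5-enoate (racemic) | CC(=O)C(CCC=C(C)C)C(=O)OC(C)(C)C
F7 | step 7 | tert-butyl (E)-2-acetyl-7-hydroxy-6-methylhept-5-enoate (racemic) | CC(=O)C(CC/C=C(\C)CO)C(=O)OC(C)(C)C
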